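## Retrosynthetic overview
1. Target ⇒ the β-resorcylate that lacks the C3 oxygen. The last and key bond is aryl C3–O, made by ortho-oxygenation and reduction of the resulting hydroxy-o-quinone in the same flask.
2. β-Resorcylate ⇒ drim-7-en-11-yl carboxylic acid + methyl 2,4-dihydroxy-5-iodobenzoate. The aryl C5–C11 bond comes from a decarboxylative nickel coupling in which the carboxyl carbon leaves as CO2.
3. Acid ⇒ (+)-sclareolide. Opening the lactone at C8–O with loss of H-7 gives the Δ7 alkene, and C5, C9 and C10 are chiral-pool centres.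
4. Rings: none is built. Rings A and B come with sclareolide and the arene comes with methyl 2,4-dihydroxybenzoate. Only the lactone ring is opened (step 1).

Assumption: the target SMILES decodes as (5S,9S,10S)-drim-7-en-11-yl, which is (1S,4aS,8aS) in naphthalene numbering and is the series of (+)-sclareolide. Drimane numbering (C11 = benzylic CH2, C12 = methyl on C8) is used for the terpene part and benzoate numbering for the arene.

## Route

**Step 1**
Reactants: 1 (+)-sclareolide
Product: 2 methyl 2-[(1S,4aS,8aS)-2,5,5,8a-tetramethyl-1,4,4a,5,6,7,8,8a-octahydronaphthalen-1-yl]acetate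
Conditions: conc. H2SO4 (0.5 equiv), MeOH, 23 °C, 24 h; chromatography on AgNO3-impregnated SiO2
Reagents that add atoms: methanol, CO
Why: Acid-catalysed E1 opening of the tertiary lactone C8–O bond combined with Fischer esterification, in which the C8 cation loses the axial H-7 to give the trisubstituted Δ7 alkene as the main isomer, methanol traps the acid so that it cannot relactonise, and C5, C9 and C10 are not touched.

**Step 2**
Reactants: 2 methyl 2-[(1S,4aS,8aS)-2,5,5,8a-tetramethyl-1,4,4a,5,6,7,8,8a-octahydronaphthalen-1-yl]acetate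
Product: 3 2-[(1S,4aS,8aS)-2,5,5,8a-tetramethyl-1,4,4a,5,6,7,8,8a-octahydronaphthalen-1-yl]acetic acid
Conditions: KOH (5 equiv), MeOH–H2O 4:1, 65 °C, 6 h; then cold 1 M HCl to pH 4
Reagents that add atoms: potassium hydroxide, [K+].[OH-]
Why: Plain ester saponification in which the alkene is γ,δ to the carbonyl and C9 is not acidic, so nothing isomerises or epimerises, and the short cold acidification avoids relactonisation.

**Step 3**
Reactants: 4 methyl 2,4-dihydroxybenzoate
Product: 5 methyl 2,4-dihydroxy-5-iodobenzoate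
Conditions: ICl (1.0 equiv), AcOH, 23 °C, 3 h
Reagents that add atoms: iodine monochloride, ClI
Why: Electrophilic aromatic iodination, which in acidic medium attacks C5 (para to the 2-OH, ortho to the 4-OH, less crowded than C3), the same site as the classical bromination of β-resorcylic acid.

**Step 4**
Reactants: 3 2-[(1S,4aS,8aS)-2,5,5,8a-tetramethyl-1,4,4a,5,6,7,8,8a-octahydronaphthalen-1-yl]acetic acid; 5 methyl 2,4-dihydroxy-5-iodobenzoate
Product: 7 methyl 5-{[(1S,4aS,8aS)-2,5,5,8a-tetramethyl-1,4,4a,5,6,7,8,8a-octahydronaphthalen-1-yl]methyl}-2,4-dihydroxybenzoate, via redox-active ester 6 (not isolated)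
Conditions: N-hydroxyphthalimide (1.0 equiv), DIC (1.05 equiv), DMA, 23 °C, 2 h; then 5 (1.5 equiv), NiBr2·dme (10 mol %), 4,4'-di-tert-butyl-2,2'-bipyridine (10 mol %), Zn dust (2 equiv), DMA, 23 °C, 16 h
Reagents that add atoms: N-hydroxyphthalimide, ON1C(=O)c2ccccc2C1=O (its atoms stay in intermediate 6 only, none remain in 7)
Why: Carbodiimide esterification followed by nickel-catalysed decarboxylative cross-electrophile coupling, in which zerovalent nickel made by Zn inserts into the C–I bond of 5, one-electron reduction of 6 releases CO2 and the primary C11 radical, the aryl nickel species captures it and reductive elimination forms the C11–aryl bond, while C9 sits one carbon away from the radical and keeps its configuration and this reductive manifold tolerates free phenols.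

**Step 5**
Reactants: 7 methyl 5-{[(1S,4aS,8aS)-2,5,5,8a-tetramethyl-1,4,4a,5,6,7,8,8a-octahydronaphthalen-1-yl]methyl}-2,4-dihydroxybenzoate
Product: 9 methyl 5-{[(1S,4aS,8aS)-2,5,5,8a-tetramethyl-1,4,4a,5,6,7,8,8a-octahydronaphthalen-1-yl]methyl}-2,3,4-trihydroxybenzoate, via hydroxy-o-quinone 8 (not isolated)
Conditions: IBX (1.1 equiv), DMF, 0 → 23 °C, dark, 2 h; then Na2S2O4 (3 equiv), aq. NaH2PO4 (pH 5–6)/EtOAc, argon, 10 min
Reagents that add atoms: IBX (2-iodoxybenzoic acid), O=C1OI(=O)(O)c2ccccc12
Why: Proposed new method: ortho-oxygenation of a β-resorcylate at the carbon between its two hydroxyls by a pentavalent iodine reagent, not shown so far for resorcylates or as a way to a pyrogallol; the free 4-OH (the 2-OH is held in the hydrogen bond to the ester) exchanges onto the iodine of IBX, the iodyl oxygen is passed intramolecularly to C3, which is the only ortho carbon bearing hydrogen and the most nucleophilic ring carbon (ortho to both OH groups, meta to the ester, far less crowded than C5), iodine drops to the trivalent state, rearomatisation gives an iodine-bound pyrogallol that collapses to hydroxy-o-quinone 8 and 2-iodobenzoic acid (monovalent iodine), the electron-poor 8 resists further oxidation and Na2S2O4 reduces it to 9 in the same flask, and the unactivated Δ7 alkene, the ester and the three stereocentres are inert to IBX at room temperature; the closest known reaction type is the IBX oxidation of electron-rich monophenols to o-quinones with reductive work-up to catechols.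

## Compound list
1 | (+)-sclareolide, (3aR,5aS,9aS,9bR)-3a,6,6,9a-tetramethyldecahydronaphtho[2,1-b]furan-2(1H)-one | O=C1C[C@H]2[C@](C)(O1)CC[C@H]3C(C)(C)CCC[C@]23C | starting material
2 | methyl 2-[(1S,4aS,8aS)-2,5,5,8a-tetramethyl-1,4,4a,5,6,7,8,8a-octahydronaphthalen-1-yl]acetate | COC(=O)C[C@H]1C(C)=CC[C@H]2C(C)(C)CCC[C@]12C | intermediate
3 | 2-[(1S,4aS,8aS)-2,5,5,8a-tetramethyl-1,4,4a,5,6,7,8,8a-octahydronaphthalen-1-yl]acetic acid | OC(=O)C[C@H]1C(C)=CC[C@H]2C(C)(C)CCC[C@]12C | intermediate
4 | methyl 2,4-dihydroxybenzoate | COC(=O)c1ccc(O)cc1O | starting material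
5 | methyl 2,4-dihydroxy-5-iodobenzoate | COC(=O)c1cc(I)c(O)cc1O | intermediate
6 | 1,3-dioxoisoindolin-2-yl 2-[(1S,4aS,8aS)-2,5,5,8a-tetramethyl-1,4,4a,5,6,7,8,8a-octahydronaphthalen-1-yl]acetate (redox-active ester, not isolated) | O=C(C[C@H]1C(C)=CC[C@H]2C(C)(C)CCC[C@]12C)ON1C(=O)c2ccccc2C1=O | intermediate
7 | methyl 5-{[(1S,4aS,8aS)-2,5,5,8a-tetramethyl-1,4,4a,5,6,7,8,8a-octahydronaphthalen-1-yl]methyl}-2,4-dihydroxybenzoate | COC(=O)c1cc(C[C@H]2C(C)=CC[C@H]3C(C)(C)CCC[C@]23C)c(O)cc1O | intermediate
8 | methyl 2-hydroxy-3,4-dioxo-5-{[(1S,4aS,8aS)-2,5,5,8a-tetramethyl-1,4,4a,5,6,7,8,8a-octahydronaphthalen-1-yl]methyl}cyclohexa-1,5-diene-1-carboxylate (hydroxy-o-quinone, not isolated) | COC(=O)C1=C(O)C(=O)C(=O)C(C[C@H]2C(C)=CC[C@H]3C(C)(C)CCC[C@]23C)=C1 | intermediate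
9 | methyl 5-{[(1S,4aS,8aS)-2,5,5,8a-tetramethyl-1,4,4a,5,6,7,8,8a-octahydronaphthalen-1-yl]methyl}-2,3,4-trihydroxybenzoate (CNP0185238.1) | COC(=O)c1cc(C[C@H]2C(C)=CC[C@H]3C(C)(C)CCC[C@]23C)c(O)c(O)c1O | target

## Step count and risks
Total step count: 5. Longest linear sequence: 4 (1 → 2 → 3 → 7 → 9).

**Step 5 (proposed new step).**
- The ester may make 7 too sluggish toward IBX.
- Oxygen may be delivered to the alkyl-bearing C5, giving an o-quinol.
- Intermediate 8 may tautomerise to a quinone methide before it is reduced.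

The fallback uses known chemistry, sets out from 7 and comes back at 9. Magnesium-mediated ortho-formylation of 7 (MgCl2, Et3N, paraformaldehyde, MeCN, reflux) has C3 as its only free ortho carbon. It gives methyl 3-formyl-2,4-dihydroxy-5-[(5S,9S,10S)-drim-7-en-11-yl]benzoate F4. Dakin oxidation (30 % H2O2, NaOH, THF–H2O, 0 °C, argon), which leaves the unactivated alkene alone, shifts the aryl group to oxygen. This gives methyl 3-formyloxy-2,4-dihydroxy-5-[(5S,9S,10S)-drim-7-en-11-yl]benzoate F5, which is hydrolysed in the same flask to 9.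

**Step 4.**
- The free ortho-hydroxyl of 5 may slow the coupling or favour hydrodeiodination.
- Ester 6 may be used up by dimerisation.
- The homoallylic C11 radical could undergo a 1,2-vinyl shift if its capture by nickel is slow.

The fallback sets out from 3 and comes back at 7. Ester 6 is made as before but isolated. Copper-catalysed decarboxylative borylation (B2pin2, Cu(acac)2, LiOH·H2O, MgCl2, dioxane–DMF, 23 °C) gives 2-[(5S,9S,10R)-drim-7-en-11-yl]-4,4,5,5-tetramethyl-1,3,2-dioxaborolane F2. KHF2 in MeOH–H2O converts it into potassium [(5S,9S,10R)-drim-7-en-11-yl]trifluoroborate F3. A two-electron B-alkyl Suzuki–Miyaura coupling of this salt with 5 (Pd(OAc)2, RuPhos, K2CO3, toluene–H2O, 80 °C) then gives 7.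

**Step 1.** The E1 proton loss also gives the Δ8(12) and Δ8(9) isomers, and the separation may be poor.

The fallback sets out from 2 (taken as the unseparated isomer mixture) and comes back at 3. It fixes the alkene position by a regiospecific β-elimination instead of relying on E1 selectivity.
- The mixture is saponified as in step 2.
- The crude acids are iodolactonised (I2, NaHCO3, MeCN–H2O, 0 °C). For the Δ7 acid, the iodonium forms on the α face, opposite the axial C10 methyl, and the carboxylate opens it at the tertiary C8 from the β face (trans-diaxial).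
- The product is the crystalline cis-fused 7α-iodo-8-epi-sclareolide F1, which is easily separated from the products of the other isomers.
- Zn dust in AcOH–EtOH at 23 °C eliminates iodide and carboxylate and gives pure 3.

## Further compounds
F1 | step 1 | 7α-iodo-8-epi-sclareolide (cis-fused γ-lactone, 8β-O, 8α-methyl, 7α-iodo) | O=C1C[C@H]2[C@@](C)(O1)[C@H](I)C[C@H]3C(C)(C)CCC[C@]23C
F2 | step 4 | 2-[(5S,9S,10R)-drim-7-en-11-yl]-4,4,5,5-tetramethyl-1,3,2-dioxaborolane | CC1(C)OB(C[C@H]2C(C)=CC[C@H]3C(C)(C)CCC[C@]23C)OC1(C)C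
F3 | step 4 | potassium [(5S,9S,10R)-drim-7-en-11-yl]trifluoroborate | [K+].F[B-](F)(F)C[C@H]1C(C)=CC[C@H]2C(C)(C)CCC[C@]12C
F4 | step 5 | methyl 3-formyl-2,4-dihydroxy-5-[(5S,9S,10S)-drim-7-en-11-yl]benzoate | COC(=O)c1cc(C[C@H]2C(C)=CC[C@H]3C(C)(C)CCC[C@]23C)c(O)c(C=O)c1O
F5 | step 5 | methyl 3-formyloxy-2,4-dihydroxy-5-[(5S,9S,10S)-drim-7-en-11-yl]benzoate | COC(=O)c1cc(C[C@H]2C(C)=CC[C@H]3C(C)(C)CCC[C@]23C)c(O)c(OC=O)c1O
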